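**Plan**

- Retrosynthesis: cut the C3–O ester bond first (ferulic acid, joined with inversion), trace the side-chain ketone back to a terminal alkene and put Boc on nitrogen. Then return C6–H and C3–H to an N,O-ketal and a ketone, C4–C5 to an enone, and cut the N1–C6 bond to reveal a furan.
- Enabling feature: the piperidine carries oxygen on C3 next to the N-bearing C2, and C6 is α to nitrogen. N1/C2(CH3)/C3(O)–C4–C5–C6 is therefore a masked 2-(1-aminoethyl)-5-alkylfuran: furan C2–C5 become C3–C6, the furan oxygen leaves the ring, and N1 with C2 enter it.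
- Forward: the Boc-protected furylethylamine is alkylated at furan C5 with the C12 alkenyl chain. Oxidative dearomatisation then expands the five-membered furan to the six-membered dihydropyridinone, the only ring made. Ketal lock, two hydride reductions, ionic hydrogenation, Wacker oxidation, Mitsunobu esterification and Boc removal follow.
- Stereochemistry: C2 comes from chiral-pool amine 1. C3 is set by hydride attack anti to the axial 2-methyl group and then inverted in the Mitsunobu step. C6 is set by axial hydride addition to the N-acyliminium ion on the methyl face; both controls rest on A(1,3) strain with the Boc group.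

Key step: step 3

Remark: the target is read as the free base (2S,3R,6S), with the 2-methyl group trans to both the C3 acyloxy group and the C6 chain; 1, 3 and 14 are taken as catalogue chemicals; 7–10 are mixtures at C6, which is reset in step 7.

**Route**

Step 1
Reactants: 1 (S)-1-(furan-2-yl)ethan-1-amine
Product: 2 tert-butyl N-[(1S)-1-(furan-2-yl)ethyl]carbamate
Conditions: Boc2O, Et3N, CH2Cl2, 0 °C to rt
Reagents that add atoms: di-tert-butyl dicarbonate, CC(C)(C)OC(=O)OC(=O)OC(C)(C)C
Why: Standard carbamate protection of a primary amine, which supplies the acidic N–H needed for the later ring closure and the N-acyl group whose A(1,3) strain steers steps 6 and 7, without touching the stereocentre.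

Step 2
Reactants: 2 tert-butyl N-[(1S)-1-(furan-2-yl)ethyl]carbamate, 3 12-bromododec-1-ene
Product: 5 tert-butyl N-[(1S)-1-[5-(dodec-11-en-1-yl)furan-2-yl]ethyl]carbamate, via dilithiated carbamate 4 (not isolated)
Conditions: n-BuLi (2.1 equiv), THF, −78 to −10 °C; then 3 (1.3 equiv), −78 °C to rt; H2O
Reagents that add atoms: none
Why: Ring α-metalation of a furan followed by SN2 alkylation, in which the second equivalent of n-BuLi (no diamine additive) should remove the most acidic ring proton at C5 while the N-lithio carbamate disfavours deprotonation of the adjacent tertiary C–H, so the stereocentre should survive and the 5-furyllithium should outrun the carbamate anion towards the primary bromide.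

Step 3
Reactants: 5 tert-butyl N-[(1S)-1-[5-(dodec-11-en-1-yl)furan-2-yl]ethyl]carbamate
Product: 7 tert-butyl (2S)-6-(dodec-11-en-1-yl)-6-hydroxy-2-methyl-3-oxo-3,6-dihydro-2H-pyridine-1-carboxylate, via ring-opened (Z)-enedione 6 (not isolated)
Conditions: mCPBA (1.1 equiv), CH2Cl2, 0 °C; crude product used directly
Reagents that add atoms: mCPBA, O=C(OO)c1cccc(Cl)c1
Why: The peracid transfers one oxygen to the electron-rich 2,5-dialkylfuran, and the oxidised furan collapses to (Z)-ene-1,4-dione 6, in which one carbonyl oxygen is the former furan oxygen and the other comes from the peracid; the carbamate N–H then adds to the C6 ketone, so the five-membered furan is exchanged for the six-membered N1/C2–C6 ring with a C3 ketone and a C6 hemiaminal. The closest known reaction type is the aza-Achmatowicz oxidative rearrangement of N-acyl furfurylamines. The ring closes by 6-exo-trig addition of nitrogen to the C6 carbonyl, which the (Z)-alkene holds within reach. The only new stereocentre, hemiaminal carbon C6, is not controlled and need not be, because it is re-formed in step 7, while C2 is carried through unchanged from 1. The step needs chemoselective oxidation of the furan over the terminal alkene and the product enone, which the far higher nucleophilicity of the furan towards a single equivalent of peracid at 0 °C should secure.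

Step 4
Reactants: 7 tert-butyl (2S)-6-(dodec-11-en-1-yl)-6-hydroxy-2-methyl-3-oxo-3,6-dihydro-2H-pyridine-1-carboxylate
Product: 8 tert-butyl (2S)-6-(dodec-11-en-1-yl)-6-methoxy-2-methyl-3-oxo-3,6-dihydro-2H-pyridine-1-carboxylate
Conditions: MeOH, PPTS (10 mol %), 3 Å molecular sieves, 0 °C to rt
Reagents that add atoms: methanol, CO
Why: Acid-catalysed hemiaminal-to-N,O-ketal exchange through the tertiary N-acyliminium ion (the usual O-alkylation of aza-Achmatowicz hemiaminals) locks the ring so that the hydride reagents of steps 5 and 6 cannot open it to a 1,4-diketone, C6 remaining a mixture.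

Step 5
Reactants: 8 tert-butyl (2S)-6-(dodec-11-en-1-yl)-6-methoxy-2-methyl-3-oxo-3,6-dihydro-2H-pyridine-1-carboxylate
Product: 9 tert-butyl (2S)-6-(dodec-11-en-1-yl)-6-methoxy-2-methyl-3-oxopiperidine-1-carboxylate
Conditions: [(Ph3P)CuH]6 (0.25 equiv, 1.5 equiv of hydride), H2O (2 equiv), degassed toluene/THF, rt
Reagents that add atoms: none
Why: Copper hydride conjugate reduction of an enone, in which the phosphine-bound CuH should deliver hydride only to the β-carbon C5 and leave the isolated terminal alkene, the carbamate and the N,O-ketal untouched, which catalytic hydrogenation could not do.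

Step 6
Reactants: 9 tert-butyl (2S)-6-(dodec-11-en-1-yl)-6-methoxy-2-methyl-3-oxopiperidine-1-carboxylate
Product: 10 tert-butyl (2S,3S)-6-(dodec-11-en-1-yl)-3-hydroxy-6-methoxy-2-methylpiperidine-1-carboxylate
Conditions: NaBH4, MeOH, −40 °C
Reagents that add atoms: none
Why: Substrate-controlled borohydride reduction of a cyclic ketone, in which A(1,3) strain with the Boc group holds the 2-methyl group axial so that hydride should attack C3 axially from the opposite face and place the new hydroxyl cis to the methyl group (3S).

Step 7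
Reactants: 10 tert-butyl (2S,3S)-6-(dodec-11-en-1-yl)-3-hydroxy-6-methoxy-2-methylpiperidine-1-carboxylate
Product: 12 tert-butyl (2S,3S,6S)-6-(dodec-11-en-1-yl)-3-hydroxy-2-methylpiperidine-1-carboxylate, via cyclic N-acyliminium ion 11 (not isolated)
Conditions: Et3SiH (3 equiv), BF3·OEt2 (1.5 equiv), CH2Cl2, −78 °C
Reagents that add atoms: none
Why: Ionic hydrogenation of an N,O-ketal, in which BF3 ionises the methoxy group to cation 11 whose half-chair again carries the 2-methyl group axial, so that stereoelectronically preferred chair-like axial hydride transfer from the silane to C6 on the methyl face should put the chain trans to the methyl group (6S), as in the trans-selective reductions of 2,6-dialkyl N-acyl tetrahydropyridinium ions, while the equatorial C3 hydroxyl cannot reach C6.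

Step 8
Reactants: 12 tert-butyl (2S,3S,6S)-6-(dodec-11-en-1-yl)-3-hydroxy-2-methylpiperidine-1-carboxylate
Product: 13 tert-butyl (2S,3S,6S)-3-hydroxy-2-methyl-6-(11-oxododecyl)piperidine-1-carboxylate
Conditions: PdCl2 (10 mol %), CuCl (1 equiv), O2 (1 atm), DMF/H2O (7:1), rt
Reagents that add atoms: water, O
Why: Tsuji–Wacker oxidation, in which Markovnikov hydroxypalladation of the unhindered terminal alkene should give the methyl ketone while the secondary alcohol and the carbamate are inert, and it is placed before the phenol enters so that no electron-rich arene meets the copper/oxygen couple.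

Step 9
Reactants: 13 tert-butyl (2S,3S,6S)-3-hydroxy-2-methyl-6-(11-oxododecyl)piperidine-1-carboxylate, 14 (E)-ferulic acid
Product: 15 tert-butyl (2S,3R,6S)-3-{[(2E)-3-(4-hydroxy-3-methoxyphenyl)prop-2-enoyl]oxy}-2-methyl-6-(11-oxododecyl)piperidine-1-carboxylate
Conditions: PPh3, DIAD, THF, 0 °C to rt
Reagents that add atoms: none
Why: Mitsunobu esterification, in which the carboxylate should displace the phosphorus-activated C3 oxygen by SN2 with inversion (3S to 3R), placing the ester trans to the 2-methyl group and cis to the C6 chain, the far more acidic carboxylic acid reacting in preference to the free phenol, and a bridged carbamate from Boc participation being too strained to compete.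

Step 10
Reactants: 15 tert-butyl (2S,3R,6S)-3-{[(2E)-3-(4-hydroxy-3-methoxyphenyl)prop-2-enoyl]oxy}-2-methyl-6-(11-oxododecyl)piperidine-1-carboxylate
Product: 16 (2S,3R,6S)-2-methyl-6-(11-oxododecyl)piperidin-3-yl (2E)-3-(4-hydroxy-3-methoxyphenyl)prop-2-enoate
Conditions: TFA/CH2Cl2 (1:4), anisole, 0 °C; then aq NaHCO3
Reagents that add atoms: none
Why: Acidolysis of the tert-butyl carbamate (anisole traps the tert-butyl cation) should free the secondary amine without affecting the cinnamate ester, phenol, ketone or any stereocentre, and O-to-N acyl shift would need a strained bridged intermediate.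

**Compound list**

1 | (S)-1-(furan-2-yl)ethan-1-amine | C[C@H](N)c1ccco1 | starting material
2 | tert-butyl N-[(1S)-1-(furan-2-yl)ethyl]carbamate | C[C@H](NC(=O)OC(C)(C)C)c1ccco1 | intermediate
3 | 12-bromododec-1-ene | C=CCCCCCCCCCCBr | starting material
4 | N,5-dilithio derivative of 2 (dilithiated carbamate) | C[C@H](N([Li])C(=O)OC(C)(C)C)c1ccc([Li])o1 | intermediate
5 | tert-butyl N-[(1S)-1-[5-(dodec-11-en-1-yl)furan-2-yl]ethyl]carbamate | C[C@H](NC(=O)OC(C)(C)C)c1ccc(CCCCCCCCCCC=C)o1 | intermediate
6 | tert-butyl N-[(2S,4Z)-3,6-dioxooctadeca-4,17-dien-2-yl]carbamate | C[C@H](NC(=O)OC(C)(C)C)C(=O)/C=C\C(=O)CCCCCCCCCCC=C | intermediate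
7 | tert-butyl (2S)-6-(dodec-11-en-1-yl)-6-hydroxy-2-methyl-3-oxo-3,6-dihydro-2H-pyridine-1-carboxylate (C6 epimers) | O=C1C=CC(O)(CCCCCCCCCCC=C)N(C(=O)OC(C)(C)C)[C@H]1C | intermediate
8 | tert-butyl (2S)-6-(dodec-11-en-1-yl)-6-methoxy-2-methyl-3-oxo-3,6-dihydro-2H-pyridine-1-carboxylate (C6 epimers) | O=C1C=CC(OC)(CCCCCCCCCCC=C)N(C(=O)OC(C)(C)C)[C@H]1C | intermediate
9 | tert-butyl (2S)-6-(dodec-11-en-1-yl)-6-methoxy-2-methyl-3-oxopiperidine-1-carboxylate (C6 epimers) | O=C1CCC(OC)(CCCCCCCCCCC=C)N(C(=O)OC(C)(C)C)[C@H]1C | intermediate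
10 | tert-butyl (2S,3S)-6-(dodec-11-en-1-yl)-3-hydroxy-6-methoxy-2-methylpiperidine-1-carboxylate (C6 epimers) | O[C@H]1CCC(OC)(CCCCCCCCCCC=C)N(C(=O)OC(C)(C)C)[C@H]1C | intermediate
11 | (2S,3S)-1-(tert-butoxycarbonyl)-6-(dodec-11-en-1-yl)-3-hydroxy-2-methyl-2,3,4,5-tetrahydropyridin-1-ium methoxytrifluoroborate | O[C@H]1CCC(CCCCCCCCCCC=C)=[N+](C(=O)OC(C)(C)C)[C@H]1C.CO[B-](F)(F)F | intermediate
12 | tert-butyl (2S,3S,6S)-6-(dodec-11-en-1-yl)-3-hydroxy-2-methylpiperidine-1-carboxylate | O[C@H]1CC[C@H](CCCCCCCCCCC=C)N(C(=O)OC(C)(C)C)[C@H]1C | intermediate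
13 | tert-butyl (2S,3S,6S)-3-hydroxy-2-methyl-6-(11-oxododecyl)piperidine-1-carboxylate | O[C@H]1CC[C@H](CCCCCCCCCCC(C)=O)N(C(=O)OC(C)(C)C)[C@H]1C | intermediate
14 | (E)-ferulic acid, (2E)-3-(4-hydroxy-3-methoxyphenyl)prop-2-enoic acid | COc1cc(/C=C/C(=O)O)ccc1O | starting material
15 | tert-butyl (2S,3R,6S)-3-{[(2E)-3-(4-hydroxy-3-methoxyphenyl)prop-2-enoyl]oxy}-2-methyl-6-(11-oxododecyl)piperidine-1-carboxylate | COc1cc(/C=C/C(=O)O[C@@H]2CC[C@H](CCCCCCCCCCC(C)=O)N(C(=O)OC(C)(C)C)[C@H]2C)ccc1O | intermediate
16 | (2S,3R,6S)-2-methyl-6-(11-oxododecyl)piperidin-3-yl (2E)-3-(4-hydroxy-3-methoxyphenyl)prop-2-enoate | COc1cc(/C=C/C(=O)O[C@@H]2CC[C@H](CCCCCCCCCCC(C)=O)N[C@H]2C)ccc1O | target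

**Count and risks**

Total step count: 10. Longest linear sequence: 10 steps (1 to 16).

Steps most likely to fail:

Step 4. The tertiary hemiaminal may open to the enedione with Z-to-E isomerisation, lose water to an exocyclic ene-carbamate, or aromatise to a 3-hydroxypyridine with loss of Boc, instead of exchanging OH for OMe. The fallback sets out from 5 and avoids the free hemiaminal altogether. Electrophilic 2,5-dimethoxylation of the furan with NBS and NaHCO3 in MeOH at −40 °C should give tert-butyl N-[(1S)-1-[5-(dodec-11-en-1-yl)-2,5-dimethoxy-2,5-dihydrofuran-2-yl]ethyl]carbamate F1 as a diastereomer mixture. Catalytic PPTS in CH2Cl2/MeOH should then expel one methanol and let the carbamate nitrogen close onto C5, so that the rearranged ring keeps its methoxy group and the route is rejoined at 8.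

Step 7. Hydride transfer may lose facial selectivity if attack anti to the axial methyl group through a twist-boat competes, or the cation may be intercepted by the C3 hydroxyl and diverted to a tetrahydrofuran. The fallback sets out from 10 and sets C6 on the free imine instead of the N-acyl cation. TFA in CH2Cl2 should remove Boc and methanol to give the cyclic imine (2S,3S)-6-(dodec-11-en-1-yl)-2-methyl-2,3,4,5-tetrahydropyridin-3-ol F2. Reduction with LiAlH4 in the presence of AlMe3 (THF, −78 °C), the combination known to turn 2,6-dialkyl cyclic imines into trans-piperidines, should give (2S,3S,6S)-6-(dodec-11-en-1-yl)-2-methylpiperidin-3-ol F3. N-selective protection with Boc2O, Et3N in MeOH at 50 °C comes back to the route at 12.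

Step 9. Activation and displacement at the hindered C3 with a weakly acidic, phenol-bearing acid may be slow, so that elimination or O-alkylation of the phenol takes over. The fallback sets out from 13 and separates inversion from acylation. Mitsunobu inversion with the stronger 4-nitrobenzoic acid (PPh3, DIAD, toluene) should give tert-butyl (2S,3R,6S)-2-methyl-3-[(4-nitrobenzoyl)oxy]-6-(11-oxododecyl)piperidine-1-carboxylate F4. K2CO3 in MeOH should release the trans alcohol tert-butyl (2S,3R,6S)-3-hydroxy-2-methyl-6-(11-oxododecyl)piperidine-1-carboxylate F5. DCC/DMAP acylation with commercial (E)-4-acetoxy-3-methoxycinnamic acid, with retention, should give tert-butyl (2S,3R,6S)-3-{[(2E)-3-(4-acetoxy-3-methoxyphenyl)prop-2-enoyl]oxy}-2-methyl-6-(11-oxododecyl)piperidine-1-carboxylate F6. Selective aminolysis of the aryl acetate with pyrrolidine in CH2Cl2 at 0 °C comes back to the route at 15.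

**Further compounds**

F1 | step 4 | tert-butyl N-[(1S)-1-[5-(dodec-11-en-1-yl)-2,5-dimethoxy-2,5-dihydrofuran-2-yl]ethyl]carbamate | C[C@H](NC(=O)OC(C)(C)C)C1(OC)C=CC(OC)(CCCCCCCCCCC=C)O1
F2 | step 7 | (2S,3S)-6-(dodec-11-en-1-yl)-2-methyl-2,3,4,5-tetrahydropyridin-3-ol | O[C@H]1CCC(CCCCCCCCCCC=C)=N[C@H]1C
F3 | step 7 | (2S,3S,6S)-6-(dodec-11-en-1-yl)-2-methylpiperidin-3-ol | O[C@H]1CC[C@H](CCCCCCCCCCC=C)N[C@H]1C
F4 | step 9 | tert-butyl (2S,3R,6S)-2-methyl-3-[(4-nitrobenzoyl)oxy]-6-(11-oxododecyl)piperidine-1-carboxylate | O=C(O[C@@H]1CC[C@H](CCCCCCCCCCC(C)=O)N(C(=O)OC(C)(C)C)[C@H]1C)c1ccc(cc1)[N+](=O)[O-]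
F5 | step 9 | tert-butyl (2S,3R,6S)-3-hydroxy-2-methyl-6-(11-oxododecyl)piperidine-1-carboxylate | O[C@@H]1CC[C@H](CCCCCCCCCCC(C)=O)N(C(=O)OC(C)(C)C)[C@H]1C
F6 | step 9 | tert-butyl (2S,3R,6S)-3-{[(2E)-3-(4-acetoxy-3-methoxyphenyl)prop-2-enoyl]oxy}-2-methyl-6-(11-oxododecyl)piperidine-1-carboxylate | COc1cc(/C=C/C(=O)O[C@@H]2CC[C@H](CCCCCCCCCCC(C)=O)N(C(=O)OC(C)(C)C)[C@H]2C)ccc1OC(C)=O
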